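**Retrosynthetic overview**

- Target 27 ⇒ linoleic acid 26 + hydroxy ketone 25 (ester C–O). The 1,1-disubstituted alkene ⇒ ketone 22 (methylenation) ⇒ cyclobutanecarbaldehyde 18 + three-carbon Grignard reagent 20.
- Feature: ring A is the cyclobutane C1(H)(alkenyl)–C2(H)(3-oxobutyl)–C3(Me)2–C4H2. The C3–C4 bond has no functional group next to it, but C3 and C4 can both sit beside the nitrogen of a pyrrolidine that already holds C1 and C2 trans.
- Ring A (the only ring, closed once) ⇒ pyrrolidine 12 by loss of the nitrogen as N2 from a 1,1-diazene (contraction 5 → 4, C3–C4 bond).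
- Pyrrolidine 12 ⇒ trans γ-lactam ester 10 ⇒ nitro malonate 8 ⇒ alkylidene malonate 6 + 2-nitropropane 7. The catalytic asymmetric conjugate addition sets C2; C1 follows by equilibration to trans.
- 6 ⇒ dimethyl malonate 5 + aldehyde 4, from ozonolysis of the ketal of 6-methylhept-5-en-2-one 1.

Key step: step 8

Assumption: the sense of induction of the chiral phase-transfer catalyst on this aliphatic alkylidene malonate cannot be predicted with certainty; both antipodes of the catalyst are accessible, and the one that gives the (R)-adduct 8 is used.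

**Route**

Step 1
Reactants: 1 6-methylhept-5-en-2-one
Product: 2 2-methyl-2-(4-methylpent-3-en-1-yl)-1,3-dioxolane
Conditions: ethylene glycol, p-TsOH·H2O (cat.), toluene, reflux, azeotropic removal of water
Reagents that add atoms: ethylene glycol, OCCO
Why: Acid-catalysed ketalisation with removal of water should mask the methyl ketone as its dioxolane, the trisubstituted alkene being inert under these conditions.

Step 2
Reactants: 2 2-methyl-2-(4-methylpent-3-en-1-yl)-1,3-dioxolane
Product: 4 3-(2-methyl-1,3-dioxolan-2-yl)propanal, via ozonide 3 (not isolated)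
Conditions: O3, CH2Cl2, −78 °C; then PPh3, −78 °C → rt
Reagents that add atoms: ozone, O=[O+][O-]
Why: Ozonolysis cleaves the only C=C bond through ozonide 3 and PPh3 reduces it to the aldehyde, while the ketal carbon carries no hydrogen that ozone could attack.

Step 3
Reactants: 4 3-(2-methyl-1,3-dioxolan-2-yl)propanal; 5 dimethyl propanedioate
Product: 6 dimethyl 2-[3-(2-methyl-1,3-dioxolan-2-yl)propylidene]propanedioate
Conditions: piperidine (0.1 equiv), AcOH (0.1 equiv), benzene, reflux, azeotropic removal of water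
Reagents that add atoms: none
Why: Knoevenagel condensation under piperidinium acetate catalysis should occur at the aldehyde only and is driven by removal of water, the dioxolane tolerating the buffered medium.

Step 4
Reactants: 6 dimethyl 2-[3-(2-methyl-1,3-dioxolan-2-yl)propylidene]propanedioate; 7 2-nitropropane
Product: 8 dimethyl 2-[(3R)-2-methyl-5-(2-methyl-1,3-dioxolan-2-yl)-2-nitropentan-3-yl]propanedioate
Conditions: 7 (3 equiv), C2-symmetric N-spiro binaphthyl quaternary ammonium bromide with 3,3′-diaryl groups (chiral phase-transfer catalyst, 2 mol %), Cs2CO3 (0.3 equiv), toluene, 0 °C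
Reagents that add atoms: none
Why: Michael addition of the 2-nitropropane nitronate under chiral phase-transfer (ion-pair) catalysis, a reaction type established for nitroalkanes and alkylidene malonates, in which the chiral ammonium cation shields one enantiotopic face of the acceptor so that the new stereocentre (later ring carbon C2) should form as (R), the symmetrical nitronate creating no second centre.

Step 5
Reactants: 8 dimethyl 2-[(3R)-2-methyl-5-(2-methyl-1,3-dioxolan-2-yl)-2-nitropentan-3-yl]propanedioate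
Product: 10 methyl (3R,4R)-5,5-dimethyl-4-[2-(2-methyl-1,3-dioxolan-2-yl)ethyl]-2-oxopyrrolidine-3-carboxylate, via amino diester 9 (not isolated)
Conditions: H2 (50 bar), Raney Ni, MeOH, 60 °C; then NaOMe (0.2 equiv), MeOH, rt
Reagents that add atoms: none
Why: Catalytic hydrogenation of the tertiary nitro group gives amine 9, which closes the γ-lactam by acyl substitution on one ester, and the new C3 centre, acidic as part of a β-amido ester, is equilibrated by methoxide to the more stable trans arrangement relative to C4 (thermodynamic control).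

Step 6
Reactants: 10 methyl (3R,4R)-5,5-dimethyl-4-[2-(2-methyl-1,3-dioxolan-2-yl)ethyl]-2-oxopyrrolidine-3-carboxylate
Product: 11 [(3R,4R)-5,5-dimethyl-4-[2-(2-methyl-1,3-dioxolan-2-yl)ethyl]pyrrolidin-3-yl]methanol
Conditions: LiAlH4 (5 equiv), THF, reflux; then H2O, aq. NaOH
Reagents that add atoms: none
Why: Hydride reduction with LiAlH4 should convert the lactam carbonyl into CH2 and the ester into CH2OH in one operation, after which the former C3 centre can no longer epimerise and the ketal is untouched.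

Step 7
Reactants: 11 [(3R,4R)-5,5-dimethyl-4-[2-(2-methyl-1,3-dioxolan-2-yl)ethyl]pyrrolidin-3-yl]methanol
Product: 12 (3R,4R)-4-{[(tert-butyldiphenylsilyl)oxy]methyl}-2,2-dimethyl-3-[2-(2-methyl-1,3-dioxolan-2-yl)ethyl]pyrrolidine
Conditions: TBDPSCl (1.1 equiv), imidazole (2.2 equiv), CH2Cl2, 0 °C → rt
Reagents that add atoms: tert-butyl(chloro)diphenylsilane, CC(C)(C)[Si](Cl)(c1ccccc1)c1ccccc1
Why: Silylation with a bulky silyl chloride should take place at the primary hydroxyl only, since the nitrogen is flanked by a quaternary carbon and any N–Si bond is lost on aqueous work-up.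

Step 8
Reactants: 12 (3R,4R)-4-{[(tert-butyldiphenylsilyl)oxy]methyl}-2,2-dimethyl-3-[2-(2-methyl-1,3-dioxolan-2-yl)ethyl]pyrrolidine
Product: 16 tert-butyl{[(1S,2R)-3,3-dimethyl-2-[2-(2-methyl-1,3-dioxolan-2-yl)ethyl]cyclobutyl]methoxy}diphenylsilane, via N-aminopyrrolidine 13 (not isolated), via 1,1-diazene 14 (not isolated), via 1,4-diradical 15 (not isolated)
Conditions: PhI(OAc)2 (2.5 equiv), H2NCO2NH4 (8 equiv), CF3CH2OH (0.05 M), 80 °C
Reagents that add atoms: none
Why: Proposed new method: the iodonitrene PhI=NH, formed in the flask from PhI(OAc)2 and ammonia, aminates the ring nitrogen of 12 to give 13, the excess oxidant takes 13 on to 1,1-diazene 14, and 14 loses N2 in two stages, the weaker N–CMe2 bond breaking first, to leave singlet 1,4-diradical 15. The closest known reaction type is the iodonitrene-mediated contraction of pyrrolidines to cyclobutanes, which is established preparatively where an aryl or carbonyl group sits on the α-carbons, so a pyrrolidine with one quaternary alkyl α-carbon and one bare α-CH2 lies outside the documented scope. Ring A is closed by radical–radical combination of the C3 and C4 termini of 15, a 5 → 4 ring contraction that forms the C3–C4 bond. No new stereocentre arises, and because C1 and C2 never carry spin, their trans relationship and absolute configuration should pass unchanged from 12 to 16. The step needs combination of the termini to outrun β-scission of the C1–C2 bond and intramolecular 1,5-hydrogen transfer; in its favour, 15 is born folded with its termini at bonding distance, both groups on C1 and C2 are saturated so that scission would give only unconjugated alkenes, and the dilution keeps 14 from dimerising to a tetrazene.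

Step 9
Reactants: 16 tert-butyl{[(1S,2R)-3,3-dimethyl-2-[2-(2-methyl-1,3-dioxolan-2-yl)ethyl]cyclobutyl]methoxy}diphenylsilane
Product: 17 [(1S,2R)-3,3-dimethyl-2-[2-(2-methyl-1,3-dioxolan-2-yl)ethyl]cyclobutyl]methanol
Conditions: Bu4NF (1.5 equiv), THF, rt
Reagents that add atoms: none
Why: Fluoride-induced cleavage of the Si–O bond (desilylation) leaves the ketal and both stereocentres unaffected.

Step 10
Reactants: 17 [(1S,2R)-3,3-dimethyl-2-[2-(2-methyl-1,3-dioxolan-2-yl)ethyl]cyclobutyl]methanol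
Product: 18 (1S,2R)-3,3-dimethyl-2-[2-(2-methyl-1,3-dioxolan-2-yl)ethyl]cyclobutane-1-carbaldehyde
Conditions: Pr4N[RuO4] (5 mol %), N-methylmorpholine N-oxide (1.5 equiv), 4 Å MS, CH2Cl2, rt
Reagents that add atoms: none
Why: Ley–Griffith oxidation under neutral conditions should stop at the aldehyde and keep the dioxolane intact, and C1, now α to the carbonyl, already has the thermodynamically preferred trans configuration.

Step 11
Reactants: 18 (1S,2R)-3,3-dimethyl-2-[2-(2-methyl-1,3-dioxolan-2-yl)ethyl]cyclobutane-1-carbaldehyde; 19 (3-bromopropoxy)(tert-butyl)dimethylsilane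
Product: 21 4-[(tert-butyldimethylsilyl)oxy]-1-[(1S,2R)-3,3-dimethyl-2-[2-(2-methyl-1,3-dioxolan-2-yl)ethyl]cyclobutyl]butan-1-ol (both carbinol epimers), via Grignard reagent 20 (not isolated)
Conditions: 19, Mg, I2 (cat.), THF, 40 °C; then 18, THF, −78 → 0 °C; aq. NH4Cl
Reagents that add atoms: none
Why: Grignard addition to the aldehyde builds the three-carbon side chain, and the new carbinol centre, formed without control, is of no consequence because it is oxidised in step 12.

Step 12
Reactants: 21 4-[(tert-butyldimethylsilyl)oxy]-1-[(1S,2R)-3,3-dimethyl-2-[2-(2-methyl-1,3-dioxolan-2-yl)ethyl]cyclobutyl]butan-1-ol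
Product: 22 4-[(tert-butyldimethylsilyl)oxy]-1-[(1S,2R)-3,3-dimethyl-2-[2-(2-methyl-1,3-dioxolan-2-yl)ethyl]cyclobutyl]butan-1-one
Conditions: Pr4N[RuO4] (5 mol %), N-methylmorpholine N-oxide (1.5 equiv), 4 Å MS, CH2Cl2, rt
Reagents that add atoms: none
Why: Ley–Griffith oxidation of the secondary alcohol removes the uncontrolled carbinol centre under neutral conditions that spare the silyl ether and the ketal.

Step 13
Reactants: 22 4-[(tert-butyldimethylsilyl)oxy]-1-[(1S,2R)-3,3-dimethyl-2-[2-(2-methyl-1,3-dioxolan-2-yl)ethyl]cyclobutyl]butan-1-one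
Product: 23 tert-butyl({4-[(1S,2R)-3,3-dimethyl-2-[2-(2-methyl-1,3-dioxolan-2-yl)ethyl]cyclobutyl]pent-4-en-1-yl}oxy)dimethylsilane
Conditions: Ph3PCH3Br (2.5 equiv), KOtBu (2.3 equiv), THF, 0 °C → 50 °C
Reagents that add atoms: methyltriphenylphosphonium bromide, C[P+](c1ccccc1)(c1ccccc1)c1ccccc1.[Br-]
Why: Wittig methylenation with the unstabilised ylide should convert the ketone into the 1,1-disubstituted alkene, and any base-induced equilibration at C1 can only reinforce the favoured trans arrangement.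

Step 14
Reactants: 23 tert-butyl({4-[(1S,2R)-3,3-dimethyl-2-[2-(2-methyl-1,3-dioxolan-2-yl)ethyl]cyclobutyl]pent-4-en-1-yl}oxy)dimethylsilane
Product: 25 4-[(1R,4S)-4-(5-hydroxypent-1-en-2-yl)-2,2-dimethylcyclobutyl]butan-2-one, via hydroxy ketal 24 (not isolated)
Conditions: Bu4NF (1.5 equiv), THF, rt; then 2 M aq. HCl added, rt
Reagents that add atoms: water, O
Why: Fluoride desilylation frees the primary alcohol 24 and dilute aqueous acid then hydrolyses the dioxolane (ketal hydrolysis) under conditions too mild to protonate the 1,1-disubstituted alkene.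

Step 15
Reactants: 25 4-[(1R,4S)-4-(5-hydroxypent-1-en-2-yl)-2,2-dimethylcyclobutyl]butan-2-one; 26 (9Z,12Z)-octadeca-9,12-dienoic acid (linoleic acid)
Product: 27 4-[(1S,2R)-3,3-dimethyl-2-(3-oxobutyl)cyclobutyl]pent-4-en-1-yl (9Z,12Z)-octadeca-9,12-dienoate (IN0146)
Conditions: EDC·HCl (1.5 equiv), DMAP (0.2 equiv), CH2Cl2, 0 °C → rt, argon, dark
Reagents that add atoms: none
Why: Steglich esterification with a carbodiimide and DMAP acylates the primary alcohol at room temperature without migration or isomerisation of the skipped (9Z,12Z)-diene.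

**Compound list**

1 | 6-methylhept-5-en-2-one | CC(C)=CCCC(C)=O | starting material
2 | 2-methyl-2-(4-methylpent-3-en-1-yl)-1,3-dioxolane | CC(C)=CCCC1(C)OCCO1 | intermediate
3 | 3,3-dimethyl-5-[2-(2-methyl-1,3-dioxolan-2-yl)ethyl]-1,2,4-trioxolane (ozonide) | CC1(C)OOC(CCC2(C)OCCO2)O1 | intermediate
4 | 3-(2-methyl-1,3-dioxolan-2-yl)propanal | O=CCCC1(C)OCCO1 | intermediate
5 | dimethyl propanedioate | COC(=O)CC(=O)OC | starting material
6 | dimethyl 2-[3-(2-methyl-1,3-dioxolan-2-yl)propylidene]propanedioate | COC(=O)C(=CCCC1(C)OCCO1)C(=O)OC | intermediate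
7 | 2-nitropropane | CC(C)[N+](=O)[O-] | starting material
8 | dimethyl 2-[(3R)-2-methyl-5-(2-methyl-1,3-dioxolan-2-yl)-2-nitropentan-3-yl]propanedioate | COC(=O)C(C(=O)OC)[C@@H](CCC1(C)OCCO1)C(C)(C)[N+](=O)[O-] | intermediate
9 | dimethyl 2-[(3R)-2-amino-2-methyl-5-(2-methyl-1,3-dioxolan-2-yl)pentan-3-yl]propanedioate | COC(=O)C(C(=O)OC)[C@@H](CCC1(C)OCCO1)C(C)(C)N | intermediate
10 | methyl (3R,4R)-5,5-dimethyl-4-[2-(2-methyl-1,3-dioxolan-2-yl)ethyl]-2-oxopyrrolidine-3-carboxylate | COC(=O)[C@H]1C(=O)NC(C)(C)[C@@H]1CCC2(C)OCCO2 | intermediate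
11 | [(3R,4R)-5,5-dimethyl-4-[2-(2-methyl-1,3-dioxolan-2-yl)ethyl]pyrrolidin-3-yl]methanol | OC[C@H]1CNC(C)(C)[C@@H]1CCC2(C)OCCO2 | intermediate
12 | (3R,4R)-4-{[(tert-butyldiphenylsilyl)oxy]methyl}-2,2-dimethyl-3-[2-(2-methyl-1,3-dioxolan-2-yl)ethyl]pyrrolidine | CC(C)(C)[Si](c1ccccc1)(c1ccccc1)OC[C@H]2CNC(C)(C)[C@@H]2CCC3(C)OCCO3 | intermediate
13 | (3R,4R)-4-{[(tert-butyldiphenylsilyl)oxy]methyl}-2,2-dimethyl-3-[2-(2-methyl-1,3-dioxolan-2-yl)ethyl]pyrrolidin-1-amine | CC(C)(C)[Si](c1ccccc1)(c1ccccc1)OC[C@H]2CN(N)C(C)(C)[C@@H]2CCC3(C)OCCO3 | intermediate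
14 | 1,1-diazene of 12 (N-nitrene, ring nitrogen doubly bonded to a terminal nitrogen; ring carbons as in 12) | CC(C)(C)[Si](c1ccccc1)(c1ccccc1)OC[C@H]2C[N+](=[N-])C(C)(C)[C@@H]2CCC3(C)OCCO3 | intermediate
15 | singlet 1,4-diradical from 14 after loss of N2 (radical centres at the CMe2 carbon and at the CH2 carbon, the two CH centres configured as in 12) | CC(C)(C)[Si](c1ccccc1)(c1ccccc1)OC[C@@H]([CH2])[C@@H](CCC1(C)OCCO1)[C](C)C | intermediate
16 | tert-butyl{[(1S,2R)-3,3-dimethyl-2-[2-(2-methyl-1,3-dioxolan-2-yl)ethyl]cyclobutyl]methoxy}diphenylsilane | CC(C)(C)[Si](c1ccccc1)(c1ccccc1)OC[C@H]2CC(C)(C)[C@@H]2CCC3(C)OCCO3 | intermediate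
17 | [(1S,2R)-3,3-dimethyl-2-[2-(2-methyl-1,3-dioxolan-2-yl)ethyl]cyclobutyl]methanol | OC[C@H]1CC(C)(C)[C@@H]1CCC2(C)OCCO2 | intermediate
18 | (1S,2R)-3,3-dimethyl-2-[2-(2-methyl-1,3-dioxolan-2-yl)ethyl]cyclobutane-1-carbaldehyde | O=C[C@H]1CC(C)(C)[C@@H]1CCC2(C)OCCO2 | intermediate
19 | (3-bromopropoxy)(tert-butyl)dimethylsilane | CC(C)(C)[Si](C)(C)OCCCBr | starting material
20 | {3-[(tert-butyldimethylsilyl)oxy]propyl}magnesium bromide | CC(C)(C)[Si](C)(C)OCCC[Mg]Br | intermediate
21 | 4-[(tert-butyldimethylsilyl)oxy]-1-[(1S,2R)-3,3-dimethyl-2-[2-(2-methyl-1,3-dioxolan-2-yl)ethyl]cyclobutyl]butan-1-ol (both carbinol epimers) | CC(C)(C)[Si](C)(C)OCCCC(O)[C@H]1CC(C)(C)[C@@H]1CCC2(C)OCCO2 | intermediate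
22 | 4-[(tert-butyldimethylsilyl)oxy]-1-[(1S,2R)-3,3-dimethyl-2-[2-(2-methyl-1,3-dioxolan-2-yl)ethyl]cyclobutyl]butan-1-one | CC(C)(C)[Si](C)(C)OCCCC(=O)[C@H]1CC(C)(C)[C@@H]1CCC2(C)OCCO2 | intermediate
23 | tert-butyl({4-[(1S,2R)-3,3-dimethyl-2-[2-(2-methyl-1,3-dioxolan-2-yl)ethyl]cyclobutyl]pent-4-en-1-yl}oxy)dimethylsilane | C=C(CCCO[Si](C)(C)C(C)(C)C)[C@H]1CC(C)(C)[C@@H]1CCC2(C)OCCO2 | intermediate
24 | 4-[(1S,2R)-3,3-dimethyl-2-[2-(2-methyl-1,3-dioxolan-2-yl)ethyl]cyclobutyl]pent-4-en-1-ol | C=C(CCCO)[C@H]1CC(C)(C)[C@@H]1CCC2(C)OCCO2 | intermediate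
25 | 4-[(1R,4S)-4-(5-hydroxypent-1-en-2-yl)-2,2-dimethylcyclobutyl]butan-2-one | C=C(CCCO)[C@H]1CC(C)(C)[C@@H]1CCC(C)=O | intermediate
26 | (9Z,12Z)-octadeca-9,12-dienoic acid (linoleic acid) | CCCCC/C=C\C/C=C\CCCCCCCC(=O)O | starting material
27 | 4-[(1S,2R)-3,3-dimethyl-2-(3-oxobutyl)cyclobutyl]pent-4-en-1-yl (9Z,12Z)-octadeca-9,12-dienoate (IN0146) | C=C(CCCOC(=O)CCCCCCC/C=C\C/C=C\CCCCC)[C@H]1CC(C)(C)[C@@H]1CCC(C)=O | target

**Step count**

Total: 15 steps. Longest linear sequence: 15 steps (1 → 27).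

**Steps most likely to fail**

1. Step 8 (ring contraction). After loss of N2 the diradical may break its C1–C2 bond into two alkenes, or transfer a hydrogen from a methyl group to the primary radical, faster than its termini combine, because the primary C4 terminus has no stabilising group. Oxidation of the amine to a cyclic imine before N-amination is a second diverting process.
Fallback (known chemistry, ring A closed by a ketene–alkene [2+2] cycloaddition instead): it sets out from ketal 2 and comes back at alcohol 17.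
 - Dichloroketene (Cl3CCOCl, Zn–Cu couple, DME/Et2O) should add to the trisubstituted alkene of 2, its carbonyl carbon bonding to the less substituted alkene carbon, to give racemic 2,2-dichloro-3,3-dimethyl-4-[2-(2-methyl-1,3-dioxolan-2-yl)ethyl]cyclobutan-1-one F1.
 - Zn and NH4Cl in MeOH should remove both chlorines to give racemic 3,3-dimethyl-2-[2-(2-methyl-1,3-dioxolan-2-yl)ethyl]cyclobutan-1-one F2.
 - The van Leusen reductive cyanation (TosMIC, KOtBu, DME/EtOH) should give, after base equilibration, racemic trans-3,3-dimethyl-2-[2-(2-methyl-1,3-dioxolan-2-yl)ethyl]cyclobutane-1-carbonitrile F3.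
 - KOH in aqueous ethylene glycol at 130 °C should hydrolyse the nitrile to the racemic trans carboxylic acid F4.
 - F4 is resolved by crystallising the 1-phenylethylammonium salt of the (1S,2R)-acid F5 (the amine is used as the enantiomer with which this salt proves the less soluble one).
 - Cold dilute citric acid frees (1S,2R)-3,3-dimethyl-2-[2-(2-methyl-1,3-dioxolan-2-yl)ethyl]cyclobutane-1-carboxylic acid F6, which LiAlH4 in THF reduces to 17.

2. Step 4 (asymmetric conjugate addition). Facial discrimination by the ion pair may be poor for an alkylidene malonate with a flexible alkyl group, and base-induced migration of the double bond out of conjugation may compete with addition.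
Fallback (racemic addition and classical resolution): it sets out from 6 and 7 and comes back at amino alcohol 11.
 - DBU (0.2 equiv) in MeCN should give the racemic nitro malonate F7.
 - The conditions of step 5 should take F7 through the racemic amino diester F8 (not isolated) to the racemic trans lactam ester F9.
 - The conditions of step 6 should give the racemic trans amino alcohol F10.
 - F10 is resolved by crystallisation from acetonitrile of the 1:1 salt of the (3R,4R)-amine with enantiopure 2,3-bis[(4-methylbenzoyl)oxy]butanedioic acid F11 (the acid is of the enantiomeric series that makes this salt the less soluble one). Aqueous Na2CO3 then frees 11.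

3. Step 13 (methylenation). The basic ylide may deprotonate the α-branched ketone instead of adding to it, so that the ketone is returned on work-up.
Fallback (two-stage Peterson olefination through an isolable adduct): it sets out from ketone 22 and comes back at alkene 23.
 - Me3SiCH2MgCl with anhydrous CeCl3 in THF at −78 °C, a weakly basic organocerium reagent, should add to the carbonyl to give 5-[(tert-butyldimethylsilyl)oxy]-2-[(1S,2R)-3,3-dimethyl-2-[2-(2-methyl-1,3-dioxolan-2-yl)ethyl]cyclobutyl]-1-(trimethylsilyl)pentan-2-ol F12.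
 - KH in THF should then induce syn-elimination of the silanolate to give 23.

**Further compounds**

F1 | step 8 | 2,2-dichloro-3,3-dimethyl-4-[2-(2-methyl-1,3-dioxolan-2-yl)ethyl]cyclobutan-1-one (racemate) | O=C1C(CCC2(C)OCCO2)C(C)(C)C1(Cl)Cl
F2 | step 8 | 3,3-dimethyl-2-[2-(2-methyl-1,3-dioxolan-2-yl)ethyl]cyclobutan-1-one (racemate) | O=C1CC(C)(C)C1CCC2(C)OCCO2
F3 | step 8 | trans-3,3-dimethyl-2-[2-(2-methyl-1,3-dioxolan-2-yl)ethyl]cyclobutane-1-carbonitrile (racemate, both enantiomers written) | N#C[C@H]1CC(C)(C)[C@@H]1CCC2(C)OCCO2.N#C[C@@H]1CC(C)(C)[C@H]1CCC2(C)OCCO2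
F4 | step 8 | trans-3,3-dimethyl-2-[2-(2-methyl-1,3-dioxolan-2-yl)ethyl]cyclobutane-1-carboxylic acid (racemate, both enantiomers written) | OC(=O)[C@H]1CC(C)(C)[C@@H]1CCC2(C)OCCO2.OC(=O)[C@@H]1CC(C)(C)[C@H]1CCC2(C)OCCO2
F5 | step 8 | 1-phenylethylammonium (1S,2R)-3,3-dimethyl-2-[2-(2-methyl-1,3-dioxolan-2-yl)ethyl]cyclobutane-1-carboxylate (amine stereochemistry not shown) | [O-]C(=O)[C@H]1CC(C)(C)[C@@H]1CCC2(C)OCCO2.CC([NH3+])c1ccccc1
F6 | step 8 | (1S,2R)-3,3-dimethyl-2-[2-(2-methyl-1,3-dioxolan-2-yl)ethyl]cyclobutane-1-carboxylic acid | OC(=O)[C@H]1CC(C)(C)[C@@H]1CCC2(C)OCCO2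
F7 | step 4 | dimethyl 2-[2-methyl-5-(2-methyl-1,3-dioxolan-2-yl)-2-nitropentan-3-yl]propanedioate (racemate) | COC(=O)C(C(=O)OC)C(CCC1(C)OCCO1)C(C)(C)[N+](=O)[O-]
F8 | step 4 | dimethyl 2-[2-amino-2-methyl-5-(2-methyl-1,3-dioxolan-2-yl)pentan-3-yl]propanedioate (racemate) | COC(=O)C(C(=O)OC)C(CCC1(C)OCCO1)C(C)(C)N
F9 | step 4 | methyl trans-5,5-dimethyl-4-[2-(2-methyl-1,3-dioxolan-2-yl)ethyl]-2-oxopyrrolidine-3-carboxylate (racemate, both enantiomers written) | COC(=O)[C@H]1C(=O)NC(C)(C)[C@@H]1CCC2(C)OCCO2.COC(=O)[C@@H]1C(=O)NC(C)(C)[C@H]1CCC2(C)OCCO2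
F10 | step 4 | [trans-5,5-dimethyl-4-[2-(2-methyl-1,3-dioxolan-2-yl)ethyl]pyrrolidin-3-yl]methanol (racemate, both enantiomers written) | OC[C@H]1CNC(C)(C)[C@@H]1CCC2(C)OCCO2.OC[C@@H]1CNC(C)(C)[C@H]1CCC2(C)OCCO2
F11 | step 4 | (3R,4R)-3-(hydroxymethyl)-5,5-dimethyl-4-[2-(2-methyl-1,3-dioxolan-2-yl)ethyl]pyrrolidin-1-ium hydrogen 2,3-bis[(4-methylbenzoyl)oxy]butanedioate (stereochemistry of the enantiopure acid not shown) | OC[C@H]1C[NH2+]C(C)(C)[C@@H]1CCC2(C)OCCO2.[O-]C(=O)C(OC(=O)c1ccc(C)cc1)C(OC(=O)c1ccc(C)cc1)C(O)=O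
F12 | step 13 | 5-[(tert-butyldimethylsilyl)oxy]-2-[(1S,2R)-3,3-dimethyl-2-[2-(2-methyl-1,3-dioxolan-2-yl)ethyl]cyclobutyl]-1-(trimethylsilyl)pentan-2-ol (both carbinol epimers) | C[Si](C)(C)CC(O)(CCCO[Si](C)(C)C(C)(C)C)[C@H]1CC(C)(C)[C@@H]1CCC2(C)OCCO2
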